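## Retrosynthetic overview

1. Feature: in the cyclopentane ring, the carbinol carbon C(OH)CH3, the adjacent CH carrying the CH2 link to the six-membered acylphloroglucinol ring, and the next CH carrying isopropenyl are the C=O, Cα and Cβ of a 2-substituted cyclopent-2-enone; the two remaining ring CH2 groups are ethylene.
2. Hypercalin B ⇒ (C–CH3, methyl addition anti to the side chain) trans-2,3-disubstituted cyclopentanone ⇒ (C–isopropenyl, Rh-catalysed asymmetric 1,4-addition) 2-substituted cyclopentenone.
3. Cyclopentenone ⇒ Pauson–Khand (2+2+1) union of the C-propargylated trione, ethylene and CO.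
4. Propargyl trione ⇒ C-propargylation and dearomatising gem-diprenylation of 2,4,6-trihydroxybenzophenone.
5. Ring order: the six-membered carbocycle comes from the arene (dearomatised in step 1); the cyclopentane ring is the only ring formed, in step 3.

Key step: step 3

Assumption: the β-triketone core is written throughout as the dienol tautomer of the target SMILES (tautomers interconvert freely), and the sense of induction of (S)-BINAP in step 4 is taken by analogy with unsubstituted cyclopent-2-enone.

## Route

Step 1
Reactants: 1 2,4,6-trihydroxybenzophenone; 2 prenyl bromide (1-bromo-3-methylbut-2-ene)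
Product: 3 2-benzoyl-3,5-dihydroxy-6,6-bis(3-methylbut-2-en-1-yl)cyclohexa-2,4-dien-1-one (enol form of 2-benzoyl-4,4-diprenylcyclohexane-1,3,5-trione)
Conditions: NaOMe (3 equiv), MeOH, 0 °C; 2 (2.1 equiv), 0 °C → rt; 1 M HCl; chromatography
Reagents that add atoms: prenyl bromide (2), CC(C)=CCBr
Why: Alkylative dearomatisation of an acylphloroglucinol, in which the phenoxide is C-prenylated and then alkylated again at the same, now more electron-rich carbon to leave the enolised triketone; attack at the free ring carbon should give an aromatic 3,5-diprenyl isomer that is removed by chromatography.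

Step 2
Reactants: 3 gem-diprenyl trione; 4 propargyl bromide (3-bromoprop-1-yne)
Product: 5 2-benzoyl-3,5-dihydroxy-6,6-bis(3-methylbut-2-en-1-yl)-4-(prop-2-yn-1-yl)cyclohexa-2,4-dien-1-one
Conditions: NaOMe (2.2 equiv), MeOH, 0 °C; 4 (1.05 equiv), 0 °C → rt; 1 M HCl
Reagents that add atoms: propargyl bromide (4), C#CCBr
Why: SN2 C-alkylation of the cyclic β-triketone dianion in a protic medium at the only ring CH carbon, which is the more nucleophilic terminus because the other charge sits in the more stabilised 2-acyl-1,3-dione unit, with one equivalent of bromide limiting a second alkylation.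

Step 3
Reactants: 5 propargyl trione; 6 dicobalt octacarbonyl; 7 ethylene
Product: 9 2-benzoyl-3,5-dihydroxy-6,6-bis(3-methylbut-2-en-1-yl)-4-[(5-oxocyclopent-1-en-1-yl)methyl]cyclohexa-2,4-dien-1-one, via alkyne–dicobalt hexacarbonyl complex 8 (not isolated)
Conditions: 6 (1.1 equiv), CH2Cl2, rt; then 7 (6 bar), NMO (8 equiv), 4 Å MS, CH2Cl2, rt; 0.5 M HCl wash
Reagents that add atoms: ethylene (7), C=C; dicobalt octacarbonyl (6), source of the ring carbonyl, O=C=[Co](=C=O)(=C=O)(=C=O)[Co](=C=O)(=C=O)(=C=O)=C=O
Why: Dicobalt octacarbonyl converts the terminal alkyne of 5 into complex 8 with loss of two CO; the N-oxide then removes a CO ligand, ethylene coordinates and inserts at the unsubstituted alkyne carbon, CO inserts next to the substituted carbon, and reductive elimination with decomplexation releases the enone. This is the intermolecular Pauson–Khand reaction of a terminal alkyne with ethylene, a known way to 2-alkylcyclopent-2-enones. The one new ring is closed in an intermolecular three-component (2+2+1) mode, with two bonds to the new carbonyl carbon and one bond between the terminal alkyne carbon and ethylene, whose two carbons become the ring CH2 groups. No stereocentre is formed. The step needs regioselectivity, secured because the only alkyne substituent (the CH2 to the core) ends α to the carbonyl for steric reasons, and chemoselectivity for ethylene over the prenyl groups, secured because trisubstituted alkenes insert poorly, ethylene is in excess under pressure, and the nearest prenyl alkene could only close a seven-membered ring. The enolised triketone is a spectator acidic enough to protonate part of the N-oxide, hence the excess of promoter and the acidic wash that frees the product from cobalt(II).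

Step 4
Reactants: 9 cyclopentenone; 10 isopropenylboronic acid pinacol ester
Product: 12 2-benzoyl-3,5-dihydroxy-6,6-bis(3-methylbut-2-en-1-yl)-4-{[(1R,5S)-2-oxo-5-(prop-1-en-2-yl)cyclopentyl]methyl}cyclohexa-2,4-dien-1-one (trans ketone), via (1S,5S)-cis ketone 11 (not isolated)
Conditions: 10 (5 equiv), [RhCl(C2H4)2]2 (5 mol %), (S)-BINAP (11 mol %), KOH (3 equiv), dioxane/H2O 10:1, 90 °C (addition and C-2 equilibration in one pot); 1 M HCl to pH 4
Reagents that add atoms: isopropenylboronic acid pinacol ester (10), C=C(C)B1OC(C)(C)C(C)(C)O1
Why: Hayashi–Miyaura rhodium-catalysed asymmetric 1,4-addition, in which the isopropenyl–Rh(I)/(S)-BINAP species carbometalates one enantiotopic face of the enone and sets the isopropenyl-bearing carbon as S (the other ligand enantiomer is used if the sense proves reversed), while the adjacent α-carbon epimerises through the enolate in the hot basic medium to the more stable trans ketone; the triketone is present as its inert dipotassium salt, and its binding to rhodium parallels the Rh(acac) precatalysts of this reaction.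

Step 5
Reactants: 12 trans ketone; 13 methylmagnesium bromide
Product: 14 hypercalin B, 2-benzoyl-3,5-dihydroxy-4-{[(1R,2S,5S)-2-hydroxy-2-methyl-5-(prop-1-en-2-yl)cyclopentyl]methyl}-6,6-bis(3-methylbut-2-en-1-yl)cyclohexa-2,4-dien-1-one
Conditions: 13 (6 equiv), anhydrous CeCl3 (6 equiv), THF, −78 → 0 °C; 0.5 M HCl to pH 4, 0 °C
Reagents that add atoms: methylmagnesium bromide (13), C[Mg]Br
Why: Organocerium (Imamoto) 1,2-addition, in which the first two equivalents turn the triketone into an unreactive dienolate dianion and the weakly basic methylcerium species adds to the only remaining electrophilic carbonyl without enolising it, attacking anti to the adjacent CH2–core substituent so that methyl ends trans and hydroxyl cis to the side chain (S carbinol carbon).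

## Compound list

1 | 2,4,6-trihydroxybenzophenone | O=C(c1ccccc1)c1c(O)cc(O)cc1O | starting material
2 | prenyl bromide (1-bromo-3-methylbut-2-ene) | CC(C)=CCBr | starting material
3 | 2-benzoyl-3,5-dihydroxy-6,6-bis(3-methylbut-2-en-1-yl)cyclohexa-2,4-dien-1-one | O=C(c1ccccc1)C1=C(O)C=C(O)C(CC=C(C)C)(CC=C(C)C)C1=O | intermediate
4 | propargyl bromide (3-bromoprop-1-yne) | C#CCBr | starting material
5 | 2-benzoyl-3,5-dihydroxy-6,6-bis(3-methylbut-2-en-1-yl)-4-(prop-2-yn-1-yl)cyclohexa-2,4-dien-1-one | C#CCC1=C(O)C(CC=C(C)C)(CC=C(C)C)C(=O)C(C(=O)c2ccccc2)=C1O | intermediate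
6 | dicobalt octacarbonyl | O=C=[Co](=C=O)(=C=O)(=C=O)[Co](=C=O)(=C=O)(=C=O)=C=O | starting material
7 | ethylene | C=C | starting material
8 | μ-alkyne dicobalt hexacarbonyl complex of 5 (C2Co2 tetrahedrane) | O=C=[Co]12(=C=O)(=C=O)[Co]3(=C=O)(=C=O)(=C=O)C1(CC4=C(O)C(CC=C(C)C)(CC=C(C)C)C(=O)C(C(=O)c5ccccc5)=C4O)C23[H] | intermediate
9 | 2-benzoyl-3,5-dihydroxy-6,6-bis(3-methylbut-2-en-1-yl)-4-[(5-oxocyclopent-1-en-1-yl)methyl]cyclohexa-2,4-dien-1-one | O=C1CCC=C1CC1=C(O)C(CC=C(C)C)(CC=C(C)C)C(=O)C(C(=O)c2ccccc2)=C1O | intermediate
10 | isopropenylboronic acid pinacol ester | C=C(C)B1OC(C)(C)C(C)(C)O1 | starting material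
11 | cis ketone, 4-{[(1S,5S)-2-oxo-5-(prop-1-en-2-yl)cyclopentyl]methyl} epimer of 12 | C=C(C)[C@H]1CCC(=O)[C@H]1CC1=C(O)C(CC=C(C)C)(CC=C(C)C)C(=O)C(C(=O)c2ccccc2)=C1O | intermediate
12 | trans ketone, 2-benzoyl-3,5-dihydroxy-6,6-bis(3-methylbut-2-en-1-yl)-4-{[(1R,5S)-2-oxo-5-(prop-1-en-2-yl)cyclopentyl]methyl}cyclohexa-2,4-dien-1-one | C=C(C)[C@H]1CCC(=O)[C@@H]1CC1=C(O)C(CC=C(C)C)(CC=C(C)C)C(=O)C(C(=O)c2ccccc2)=C1O | intermediate
13 | methylmagnesium bromide | C[Mg]Br | starting material
14 | hypercalin B | C=C(C)[C@H]1CC[C@](C)(O)[C@@H]1CC1=C(O)C(CC=C(C)C)(CC=C(C)C)C(=O)C(C(=O)c2ccccc2)=C1O | target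

## Step count

Total steps: 5. Longest linear sequence: 5 steps (from 1).

## Steps most likely to fail

**Step 3 (Pauson–Khand).** The cycloaddition may stall through binding of cobalt by the chelating enolised triketone, through protonation of the N-oxide promoter, or through slow ethylene insertion that lets the complex decompose. The new enone may also be trapped by reversible conjugate addition of a neighbouring enol oxygen. The fallback reaches the same enone without the alkyne; it sets out from 3 (step 2 is omitted) and returns at 9. Commercial 2-(hydroxymethyl)cyclopent-2-en-1-one F1, the Morita–Baylis–Hillman adduct of cyclopentenone and formaldehyde, is acetylated (Ac2O, pyridine, DMAP) to (5-oxocyclopent-1-en-1-yl)methyl acetate F2. Tsuji–Trost allylation of 3 with F2 (Pd(PPh3)4, THF, rt) should ionise the acetate to a 2-acyl π-allylpalladium species. The soft trione enolate should attack it at the exocyclic CH2 terminus to give the conjugated enone 9.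

**Step 4 (asymmetric conjugate addition).** Carbometalation of the α-substituted enone may be slow, so that protodeboronation of the alkenylboron reagent outruns it. Facial selectivity may be eroded by the α-substituent, or rhodium may be held as a diketonate. The fallback gives up catalyst control; it sets out from 9 and returns at 12. Copper-mediated conjugate addition (isopropenylmagnesium bromide in excess, CuBr·SMe2, TMSCl, THF, −78 °C, on the pre-formed enolate salt of 9) followed by basic equilibration should give the racemic trans ketone F3. This is separated into its enantiomers by preparative chromatography on a chiral stationary phase to give 12.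

**Step 1 (gem-diprenylation).** Regiocontrol of the second prenylation may be poor, with attack at the unsubstituted ring carbon and over-alkylation taking most of the material. The fallback blocks that carbon; it sets out from prenyl bromide 2 and, in place of 1, commercial methyl 2,4,6-trihydroxybenzoate F4, and returns at 3. Friedel–Crafts benzoylation (PhCOCl, AlCl3, nitrobenzene) should give methyl 3-benzoyl-2,4,6-trihydroxybenzoate F5, which has only one free ring carbon. Double prenylation (2, NaOMe, MeOH) can then only lead to methyl 3-benzoyl-2,4-dihydroxy-5,5-bis(3-methylbut-2-en-1-yl)-6-oxocyclohexa-1,3-diene-1-carboxylate F6. Saponification (aq. NaOH, 60 °C) and decarboxylation of the vinylogous β-keto acid on acidification should give 3.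

## Further compounds

F1 | step 3 | 2-(hydroxymethyl)cyclopent-2-en-1-one | O=C1CCC=C1CO
F2 | step 3 | (5-oxocyclopent-1-en-1-yl)methyl acetate | CC(=O)OCC1=CCCC1=O
F3 | step 4 | racemic trans ketone (12 and its enantiomer) | C=C(C)[C@H]1CCC(=O)[C@@H]1CC1=C(O)C(CC=C(C)C)(CC=C(C)C)C(=O)C(C(=O)c2ccccc2)=C1O.C=C(C)[C@@H]1CCC(=O)[C@H]1CC1=C(O)C(CC=C(C)C)(CC=C(C)C)C(=O)C(C(=O)c2ccccc2)=C1O
F4 | step 1 | methyl 2,4,6-trihydroxybenzoate | COC(=O)c1c(O)cc(O)cc1O
F5 | step 1 | methyl 3-benzoyl-2,4,6-trihydroxybenzoate | COC(=O)c1c(O)c(C(=O)c2ccccc2)c(O)cc1O
F6 | step 1 | methyl 3-benzoyl-2,4-dihydroxy-5,5-bis(3-methylbut-2-en-1-yl)-6-oxocyclohexa-1,3-diene-1-carboxylate | COC(=O)C1=C(O)C(C(=O)c2ccccc2)=C(O)C(CC=C(C)C)(CC=C(C)C)C1=O
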